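**Assumption:** (R)-linalool and (S)-glycidol are available in ≥95% ee, and the aryl-O-TIPS and alkyl-O-TBS groups survive steps 3–17.

## Retrosynthetic overview
1. The target comes from global desilylation of 20. Compound 20 comes from a Ni-electrocatalytic decarboxylative alkenylation that joins the redox-active ester 12 (C1′–C6′ chromanyl chain) to the (E)-vinyl iodide 19 (C7′–C12′ fragment with the carbinol stereocentre).
2. Ester 12 comes from a Johnson orthoester Claisen that builds the E-C3′=C4′ alkene from isopropenyl carbinol 9. Compound 9 comes from ozonolysis of the prenyl group of chroman 7, then addition of isopropenylMgBr.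
3. Chroman 7 (the only ring formed, with the C2 quaternary stereocentre retained from (R)-linalool) comes from a photochemical Ni/Ir intramolecular O-arylation of the tertiary alcohol in aryl triflate 6. Triflate 6 comes from hydroboration/Suzuki coupling of (R)-linalool with iodophenol 3, itself made from methylhydroquinone.
4. Iodide 19 comes from Zr-catalysed methylalumination/iodination of the chiral propargylic silyl ether 18. Ether 18 comes from (S)-glycidol by Cu-catalysed opening with isobutenylMgBr, silylation, oxidation and Ohira–Bestmann homologation.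

## Route

**Step 1**
Reactants: 1 (2-methylbenzene-1,4-diol, methylhydroquinone)
Product: 2 (2-methyl-4-(triisopropylsilyloxy)phenol)
Conditions: TIPSCl (1.0 equiv), imidazole, DMF, 0 °C → rt
Reagents that add atoms: TIPSCl, CC(C)[Si](Cl)(C(C)C)C(C)C
Why: Mono-O-silylation occurs at the unhindered 4-OH, leaving the OH flanked by the methyl group free, because the bulky TIPS group differentiates the two OH groups sterically; no stereocentre is formed.

**Step 2**
Reactants: 2
Product: 3 (2-iodo-6-methyl-4-(triisopropylsilyloxy)phenol)
Conditions: NIS (1.05 equiv), MeCN, 0 °C, dark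
Reagents that add atoms: N-iodosuccinimide, O=C1CCC(=O)N1I
Why: Electrophilic aromatic iodination is directed ortho to the free phenol OH, because the para position carries OTIPS and the other ortho carbon carries CH3. This puts iodine at the future C4a; no stereocentre is formed.

**Step 3**
Reactants: 3; 4 ((R)-linalool, (3R)-3,7-dimethylocta-1,6-dien-3-ol)
Product: 5 (2-[(3R)-3-hydroxy-3,7-dimethyloct-6-en-1-yl]-6-methyl-4-(triisopropylsilyloxy)phenol)
Conditions: (i) 4 (1.2 equiv), 9-BBN, THF, rt; (ii) 3, Pd(dppf)Cl2 (5 mol%), K3PO4 (aq), THF, 60 °C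
Reagents that add atoms: none (9-BBN supplies only H; boron and iodine are lost)
Why: This is hydroboration/B-alkyl Suzuki–Miyaura coupling. 9-BBN hydroborates only the monosubstituted vinyl group (anti-Markovnikov), and the alkyl borane couples to the aryl iodide to form the C4a–C4 bond. The tertiary stereocentre is untouched, so it stays (R).

**Step 4**
Reactants: 5
Product: 6 (aryl triflate of 5)
Conditions: PhNTf2 (1.3 equiv), Et3N, DMAP (cat.), CH2Cl2, rt → 40 °C
Reagents that add atoms: N-phenylbis(trifluoromethanesulfonimide), O=S(=O)(C(F)(F)F)N(c1ccccc1)S(=O)(=O)C(F)(F)F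
Why: The acidic phenol is triflated chemoselectively over the tertiary alcohol, which installs the leaving group at the future C8a (O-sulfonylation, no stereocentre change).

**Step 5**
Reactants: 6
Product: 7 ((2R)-2,8-dimethyl-2-(4-methylpent-3-en-1-yl)-6-(triisopropylsilyloxy)chromane)
Conditions: NiBr2·dme (10 mol%), dtbbpy (10 mol%), [Ir{dF(CF3)ppy}2(dtbbpy)]PF6 (1 mol%), quinuclidine (2 equiv), DMA (0.02 M), blue LEDs (450 nm), 30 °C, 24 h
Reagents that add atoms: none (TfOH is lost)
Why: Proposed new method: intramolecular Ni/photoredox O-arylation of a tertiary alcohol with an ortho,ortho-disubstituted, electron-rich aryl triflate to close the 2,2-disubstituted chroman. Ni(0) adds oxidatively to Ar–OTf, and the deprotonated tertiary alcohol displaces triflate from Ni(II). The excited Ir(III) then oxidises Ni(II) to Ni(III), which undergoes fast six-membered C(sp2)–O reductive elimination, and Ir(II) returns Ni(I) to Ni(0). A tertiary alcohol has no α-C–H, so it cannot undergo the hydrogen-atom-transfer and ketone side reactions seen with primary and secondary alcohols. The closest known reactions are MacMillan-type Ni/photoredox C–O coupling of aryl halides with primary/secondary alcohols and Pd-catalysed intramolecular etherification of tertiary alcohols. C2 keeps its (R) configuration because the tertiary C–O bond is never cleaved.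

**Step 6**
Reactants: 7
Product: 8 (3-[(2S)-2,8-dimethyl-6-(triisopropylsilyloxy)chroman-2-yl]propanal; the label is S only because CIP priorities change, the spatial arrangement is unchanged)
Conditions: O3, CH2Cl2, −78 °C (1.0 equiv, pale-blue endpoint); then Me2S, −78 °C → rt
Reagents that add atoms: ozone, [O-][O+]=O
Why: Ozonolysis with reductive work-up cleaves the only alkene (the prenyl group, losing acetone) much faster than it attacks the silyl aryl ether, giving the C3′ aldehyde; the quaternary stereocentre is unaffected.

**Step 7**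
Reactants: 8
Product: 9 (5-[(2S)-2,8-dimethyl-6-(triisopropylsilyloxy)chroman-2-yl]-2-methylpent-1-en-3-ol, ~1:1 epimers at C3′)
Conditions: isopropenylMgBr (1.5 equiv), THF, −78 °C → 0 °C
Reagents that add atoms: isopropenylmagnesium bromide, C=C(C)[Mg]Br
Why: Grignard addition to the aldehyde forms the allylic alcohol; the new C3′ carbinol centre is racemic but is destroyed in the next step, so its configuration is irrelevant.

**Step 8**
Reactants: 9
Product: 10 (ethyl (E)-7-[(2R)-2,8-dimethyl-6-(triisopropylsilyloxy)chroman-2-yl]-4-methylhept-4-enoate)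
Conditions: CH3C(OEt)3 (10 equiv), EtCO2H (0.1 equiv), neat, 140 °C, sealed tube, 6 h
Reagents that add atoms: triethyl orthoacetate, CC(OCC)(OCC)OCC
Why: In the Johnson orthoester Claisen ([3,3]) the ketene acetal forms C5′–C6′ and shifts the alkene to C3′=C4′. The chair transition state keeps the carbinol substituent equatorial, so the E-trisubstituted alkene forms in high selectivity and the C3′ stereocentre is erased.

**Step 9**
Reactants: 10
Product: 11 ((E)-7-[(2R)-2,8-dimethyl-6-(triisopropylsilyloxy)chroman-2-yl]-4-methylhept-4-enoic acid)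
Conditions: LiOH·H2O (5 equiv), THF/MeOH/H2O 3:1:1, 40 °C, 6 h; then aqueous HCl to pH 4
Reagents that add atoms: lithium hydroxide/water, [Li+].[OH-]
Why: Saponification of the unhindered ethyl ester; the aryl-O-TIPS group is base-stable and no stereocentre is affected.

**Step 10**
Reactants: 11
Product: 12 (N-hydroxyphthalimide ester of 11)
Conditions: NHPI (1.2 equiv), DIC (1.2 equiv), DMAP (10 mol%), CH2Cl2, rt, 3 h
Reagents that add atoms: N-hydroxyphthalimide, O=C1c2ccccc2C(=O)N1O
Why: Carbodiimide (Steglich) esterification gives the redox-active ester needed for radical decarboxylative coupling.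

**Step 11**
Reactants: 13 ((S)-glycidol, [(2S)-oxiran-2-yl]methanol)
Product: 14 ((2R)-5-methylhex-4-ene-1,2-diol)
Conditions: isobutenylMgBr (3 equiv), CuI (10 mol%), THF, −30 → 0 °C
Reagents that add atoms: 2-methylprop-1-enylmagnesium bromide, CC(C)=C[Mg]Br
Why: Cu-catalysed SN2 opening occurs at the less hindered terminal epoxide carbon. The glycidol stereocentre is not involved, so (S)-glycidol gives the diol with unchanged spatial arrangement; the label changes to R only because the CIP priorities change. This sets the C9′ carbinol stereocentre.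

**Step 12**
Reactants: 14
Product: 15 (tert-butyl{[(2R)-2-(tert-butyldimethylsilyloxy)-5-methylhex-4-en-1-yl]oxy}dimethylsilane)
Conditions: TBSCl (2.5 equiv), imidazole (5 equiv), DMF, rt, 16 h
Reagents that add atoms: TBSCl, CC(C)(C)[Si](C)(C)Cl
Why: Exhaustive silylation of both OH groups gives differentiable protection and leaves the stereocentre untouched.

**Step 13**
Reactants: 15
Product: 16 ((2R)-2-(tert-butyldimethylsilyloxy)-5-methylhex-4-en-1-ol)
Conditions: CSA (10 mol%), MeOH/CH2Cl2 1:1, 0 °C, 2 h
Reagents that add atoms: none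
Why: Acid-catalysed methanolysis removes the primary TBS ether far faster than the secondary one, and the trisubstituted alkene tolerates mild acid.

**Step 14**
Reactants: 16
Product: 17 ((2R)-2-(tert-butyldimethylsilyloxy)-5-methylhex-4-enal)
Conditions: Dess–Martin periodinane (1.5 equiv), NaHCO3, CH2Cl2, 0 °C, 1 h (product used crude)
Reagents that add atoms: none
Why: Buffered Dess–Martin oxidation of the primary alcohol is mild enough to avoid epimerising the α-silyloxy aldehyde.

**Step 15**
Reactants: 17
Product: 18 (tert-butyldimethyl{[(3R)-6-methylhept-5-en-1-yn-3-yl]oxy}silane)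
Conditions: Ohira–Bestmann reagent (1.5 equiv), K2CO3 (2 equiv), MeOH, 0 °C → rt, 6 h
Reagents that add atoms: dimethyl (1-diazo-2-oxopropyl)phosphonate, COP(=O)(OC)C(=[N+]=[N-])C(C)=O
Why: The Seyferth–Gilbert/Ohira–Bestmann homologation converts the aldehyde to the terminal alkyne (new C8′ carbon) under mild base, and the silyl-protected α-carbon keeps its configuration.

**Step 16**
Reactants: 18
Product: 19 (tert-butyldimethyl{[(1E,3R)-1-iodo-2,6-dimethylhepta-1,5-dien-3-yl]oxy}silane)
Conditions: Me3Al (3 equiv), Cp2ZrCl2 (20 mol%), CH2Cl2, 0 °C → rt, 16 h; then I2 (1.5 equiv), THF, −30 → 0 °C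
Reagents that add atoms: trimethylaluminium, C[Al](C)C; iodine, II
Why: In Negishi Zr-catalysed carboalumination the methyl adds syn to the internal alkyne carbon (C8′) and aluminium to C7′. Iodinolysis with retention gives the (E)-trisubstituted vinyl iodide; the trisubstituted prenyl alkene is inert and the C9′ stereocentre is untouched.

**Step 17**
Reactants: 12; 19
Product: 20 (the bis-silyl-protected target)
Conditions: NiBr2·glyme (10 mol%), 2,2′-bipyridine (12 mol%), DMA, undivided cell, Zn(+) | Ni-foam(−), 5 mA, rt, 8 h (19, 1.5 equiv)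
Reagents that add atoms: none (CO2 and phthalimide are lost)
Why: Ni-electrocatalytic decarboxylative alkenylation reduces the redox-active ester to the primary C6′ radical, which is captured by Ni and cross-coupled with the vinyl iodide with retention of alkene geometry, forming the C6′–C7′ bond. No stereocentre is formed.

**Step 18**
Reactants: 20
Product: 21 (sargachromanol C)
Conditions: TBAF (4 equiv), THF, 0 → 35 °C, 6 h, under argon
Reagents that add atoms: none (fluoride leaves as silyl fluoride; only H is added)
Why: Fluoride cleaves the aryl-O-TIPS and the allylic O-TBS group under mild conditions, leaving the alkenes and both stereocentres intact.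

## Compound list
1 | 2-methylbenzene-1,4-diol | Cc1cc(O)ccc1O | starting material
2 | 2-methyl-4-(triisopropylsilyloxy)phenol | Cc1cc(O[Si](C(C)C)(C(C)C)C(C)C)ccc1O | intermediate
3 | 2-iodo-6-methyl-4-(triisopropylsilyloxy)phenol | Cc1cc(O[Si](C(C)C)(C(C)C)C(C)C)cc(I)c1O | intermediate
4 | (R)-linalool | C=C[C@](C)(O)CCC=C(C)C | starting material
5 | 2-[(3R)-3-hydroxy-3,7-dimethyloct-6-en-1-yl]-6-methyl-4-(TIPSO)phenol | Cc1cc(O[Si](C(C)C)(C(C)C)C(C)C)cc(CC[C@](C)(O)CCC=C(C)C)c1O | intermediate
6 | aryl triflate of 5 | Cc1cc(O[Si](C(C)C)(C(C)C)C(C)C)cc(CC[C@](C)(O)CCC=C(C)C)c1OS(=O)(=O)C(F)(F)F | intermediate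
7 | (2R)-2,8-dimethyl-2-(4-methylpent-3-en-1-yl)-6-(TIPSO)chromane | CC(C)=CCC[C@]1(C)CCc2cc(O[Si](C(C)C)(C(C)C)C(C)C)cc(C)c2O1 | intermediate
8 | 3-[(2S)-2,8-dimethyl-6-(TIPSO)chroman-2-yl]propanal | O=CCC[C@]1(C)CCc2cc(O[Si](C(C)C)(C(C)C)C(C)C)cc(C)c2O1 | intermediate
9 | 5-[(2S)-2,8-dimethyl-6-(TIPSO)chroman-2-yl]-2-methylpent-1-en-3-ol (C3′ epimers) | C=C(C)C(O)CC[C@]1(C)CCc2cc(O[Si](C(C)C)(C(C)C)C(C)C)cc(C)c2O1 | intermediate
10 | ethyl (E)-7-[(2R)-chroman-2-yl]-4-methylhept-4-enoate (chroman as in 9) | CCOC(=O)CC/C(C)=C/CC[C@]1(C)CCc2cc(O[Si](C(C)C)(C(C)C)C(C)C)cc(C)c2O1 | intermediate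
11 | (E)-acid corresponding to 10 | OC(=O)CC/C(C)=C/CC[C@]1(C)CCc2cc(O[Si](C(C)C)(C(C)C)C(C)C)cc(C)c2O1 | intermediate
12 | N-hydroxyphthalimide ester of 11 | O=C1c2ccccc2C(=O)N1OC(=O)CC/C(C)=C/CC[C@]3(C)CCc4cc(O[Si](C(C)C)(C(C)C)C(C)C)cc(C)c4O3 | intermediate
13 | (S)-glycidol | OC[C@H]1CO1 | starting material
14 | (2R)-5-methylhex-4-ene-1,2-diol | OC[C@H](O)CC=C(C)C | intermediate
15 | (2R)-1,2-bis(TBSO)-5-methylhex-4-ene | CC(C)(C)[Si](C)(C)OC[C@H](O[Si](C)(C)C(C)(C)C)CC=C(C)C | intermediate
16 | (2R)-2-(TBSO)-5-methylhex-4-en-1-ol | OC[C@H](O[Si](C)(C)C(C)(C)C)CC=C(C)C | intermediate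
17 | (2R)-2-(TBSO)-5-methylhex-4-enal | O=C[C@H](O[Si](C)(C)C(C)(C)C)CC=C(C)C | intermediate
18 | TBS ether of (3R)-6-methylhept-5-en-1-yn-3-ol | C#C[C@H](O[Si](C)(C)C(C)(C)C)CC=C(C)C | intermediate
19 | (1E,3R)-1-iodo-2,6-dimethylhepta-1,5-dien-3-yl TBS ether | I/C=C(C)/[C@@H](CC=C(C)C)O[Si](C)(C)C(C)(C)C | intermediate
20 | bis-silyl-protected sargachromanol C | CC(C)=CC[C@@H](O[Si](C)(C)C(C)(C)C)/C(C)=C/CC/C(C)=C/CC[C@]1(C)CCc2cc(O[Si](C(C)C)(C(C)C)C(C)C)cc(C)c2O1 | intermediate
21 | sargachromanol C, (2R)-2,8-dimethyl-2-[(3E,7E,9R)-9-hydroxy-4,8,12-trimethyltrideca-3,7,11-trien-1-yl]chroman-6-ol | CC(C)=CC[C@@H](O)/C(C)=C/CC/C(C)=C/CC[C@]1(C)CCc2cc(O)cc(C)c2O1 | target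

**Total step count:** 18

**Longest linear sequence:** 12 steps (1 → 2 → 3 → 4 → 5 → 6 → 7 → 8 → 9 → 10 → 17 → 18)

**Three steps most likely to fail:**
1. **Step 5 (the proposed new step).** Oxidative addition of Ni(0) into a 2,6-disubstituted, electron-rich aryl triflate, and C–O reductive elimination from a tertiary alkoxide, may both be too slow. Fallback: thermal Pd-catalysed intramolecular etherification of 6 with a bulky biarylphosphine ligand (Pd/tBuBrettPhos, Cs2CO3, toluene, 100 °C), or of the aryl bromide made from 6 by Pd-catalysed triflate-to-bromide exchange. This replaces the radical-polar Ni/Ir manifold with a known two-electron Pd(0)/Pd(II) C–O coupling.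
2. **Step 17.** The electrochemical coupling of two complex fragments may give low yield, homocoupling, or E/Z erosion. Fallback: convert 12 to the primary iodide by Barton-type decarboxylative iodination, make the alkylzinc, and couple it with 19 under Pd-catalysed Negishi conditions. This is a two-electron route that retains alkene geometry.
3. **Step 3.** 9-BBN may react with the free tertiary alcohol or phenol, and the Suzuki coupling of the hindered, OH-bearing iodoarene may be sluggish. Fallback: Mizoroki–Heck coupling of 3 with (R)-linalool, followed by chemoselective diimide reduction of the less hindered styrenyl C=C in the presence of the trisubstituted prenyl alkene.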